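**Plan**
- Numbering: ring A is C1 (bearing the exocyclic CH2), C2, C3, C4 (CHBr), C5 (CMe2), spiro C6; ring B is C6, C7, C8, C9 (CMeBr), C10 (CHCl), C11. The enabling feature is that quaternary C6 sits next to the exocyclic C1=CH2, the γ,δ-unsaturated pattern left when an allylic ester on the C1 methylene carbon hands C7 over to C6.
- Cuts, in retrosynthetic order: C7–H (back to a C7 carboxyl), C6–C7 of ring B (sigmatropic, back to a ten-membered lactone), the lactone C–O bond, C10–C11 (allylic bromide plus a (Z)-alkenylcopper), and C5–C6 of ring A (bromonium cyclisation of an acyclic β-keto ester).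
- Forward order: ring A closes first, the C7–C10 chain is attached, the lactone ring is closed, ring B and spiro C6 arise last by ring contraction, and decarboxylation ends the route.
- Stereochemistry: C4 comes from a catalytic enantioselective bromochlorination of prenol, relayed through a bromonium ion. C9 and C10 come from a Shi epoxidation of the (Z)-alkene followed by two stereospecific anti openings. C6 comes from the folding of the halogenated tether in the rearrangement.

Key step: step 16

Remark: the sense of induction is a matter of reagent choice in step 1 (the ligand enantiomer that gives the (2R)-bromide) and in step 10 (the D-fructose-derived ketone, as the spiro model predicts; its antipode would be used if the other face were attacked).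

Step 1
Reactants: 1 3-methylbut-2-en-1-ol (prenol)
Product: 2 (2R)-2-bromo-3-chloro-3-methylbutan-1-ol
Conditions: NBS, ClTi(OiPr)3, chiral tridentate Schiff-base (salicylaldimine–amino alcohol) ligand (20 mol %), hexanes, −20 °C
Reagents that add atoms: N-bromosuccinimide, O=C1CCC(=O)N1Br; ClTi(OiPr)3, CC(C)O[Ti](Cl)(OC(C)C)OC(C)C
Why: The titanium-alkoxide-directed catalytic enantioselective bromochlorination of allylic alcohols puts bromine on C2 and chloride on the tertiary C3 anti across the alkene, so the ligand enantiomer fixes the (R) configuration of the future C4–Br centre.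

Step 2
Reactants: 2 (2R)-2-bromo-3-chloro-3-methylbutan-1-ol
Product: 3 (2R)-2-bromo-3-chloro-3-methylbutyl trifluoromethanesulfonate
Conditions: Tf2O, 2,6-lutidine, CH2Cl2, −78 °C
Reagents that add atoms: trifluoromethanesulfonic anhydride, O=S(=O)(OS(=O)(=O)C(F)(F)F)C(F)(F)F
Why: Triflate formation from a primary alcohol with a hindered pyridine base at low temperature is routine and leaves the secondary bromide and tertiary chloride untouched.

Step 3
Reactants: 3 (2R)-2-bromo-3-chloro-3-methylbutyl trifluoromethanesulfonate; 4 methyl acetoacetate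
Product: 6 methyl (6R)-6-bromo-7-chloro-7-methyl-3-oxooctanoate, via acetoacetate dianion 5 (not isolated)
Conditions: 4, NaH then n-BuLi, THF, 0 °C; then 3, −78 → −40 °C
Reagents that add atoms: none
Why: γ-Alkylation of an acetoacetate dianion with a primary triflate is an SN2 reaction that is fast at −78 °C, where it should outrun elimination, and it does not involve the C–Br stereocentre.

Step 4
Reactants: 6 methyl (6R)-6-bromo-7-chloro-7-methyl-3-oxooctanoate
Product: 7 methyl (3R)-3-bromo-2,2-dimethyl-6-oxocyclohexane-1-carboxylate (C1 epimers and enol form)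
Conditions: (CF3)2CHOH, 2,6-lutidine, 23 °C
Reagents that add atoms: none
Why: In the strongly ionising, weakly nucleophilic solvent the tertiary chloride should leave with help from the neighbouring bromine to give a configurationally defined bromonium ion, which the enol carbon of the β-keto ester traps at the tertiary carbon in a halonium-initiated cation–olefin cyclisation, so ring A forms with the C4 configuration carried over unchanged from 6.

Step 5
Reactants: 7 methyl (3R)-3-bromo-2,2-dimethyl-6-oxocyclohexane-1-carboxylate
Product: 8 methyl (5R)-5-bromo-6,6-dimethyl-2-(trifluoromethylsulfonyloxy)cyclohex-1-ene-1-carboxylate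
Conditions: Tf2O, i-Pr2NEt, CH2Cl2, −78 °C
Reagents that add atoms: trifluoromethanesulfonic anhydride, O=S(=O)(OS(=O)(=O)C(F)(F)F)C(F)(F)F
Why: Enol triflate formation from a β-keto ester can only give the tetrasubstituted C1=C6 enol triflate conjugated with the ester, which fixes the position of the ring A double bond, and at −78 °C sulfonylation should be faster than any displacement of the γ-bromide by the enolate.

Step 6
Reactants: 8 methyl (5R)-5-bromo-6,6-dimethyl-2-(trifluoromethylsulfonyloxy)cyclohex-1-ene-1-carboxylate
Product: 9 (4R)-4-bromo-2-(hydroxymethyl)-3,3-dimethylcyclohex-1-en-1-yl trifluoromethanesulfonate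
Conditions: i-Bu2AlH, CH2Cl2, −78 °C
Reagents that add atoms: none
Why: 1,2-Reduction of the ester by i-Bu2AlH at −78 °C gives the primary allylic alcohol (the future C11) without touching the enol triflate or the neopentyl-type secondary bromide.

Step 7
Reactants: 9 (4R)-4-bromo-2-(hydroxymethyl)-3,3-dimethylcyclohex-1-en-1-yl trifluoromethanesulfonate
Product: 10 (4R)-4-bromo-2-(bromomethyl)-3,3-dimethylcyclohex-1-en-1-yl trifluoromethanesulfonate
Conditions: CBr4, PPh3, CH2Cl2, 0 °C
Reagents that add atoms: tetrabromomethane, BrC(Br)(Br)Br
Why: The Appel reaction converts the primary allylic alcohol into the bromide under neutral conditions, and allylic transposition is blocked because the other allylic terminus is the fully substituted triflate-bearing carbon.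

Step 8
Reactants: 10 (4R)-4-bromo-2-(bromomethyl)-3,3-dimethylcyclohex-1-en-1-yl trifluoromethanesulfonate; 11 but-3-enylmagnesium bromide; 12 propyne
Product: 15 (4R)-4-bromo-3,3-dimethyl-2-[(2Z)-3-methylhepta-2,6-dienyl]cyclohex-1-en-1-yl trifluoromethanesulfonate, via butenylcopper 13 (not isolated), via alkenylcopper 14 (not isolated)
Conditions: 11, CuBr·SMe2, Et2O–Me2S, −45 °C; 12, −25 °C; then 10, THF, −30 → 0 °C
Reagents that add atoms: none
Why: In the Normant carbocupration the alkylcopper adds syn across propyne with copper on the terminal carbon, so the alkenylcopper carries the butenyl chain cis to the metal, and its allylation by the primary allylic bromide with retention gives the (Z)-trisubstituted C9=C10 alkene, the enol triflate and secondary bromide being inert to organocopper reagents at low temperature.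

Step 9
Reactants: 15 (4R)-4-bromo-3,3-dimethyl-2-[(2Z)-3-methylhepta-2,6-dienyl]cyclohex-1-en-1-yl trifluoromethanesulfonate
Product: 16 methyl (4R)-4-bromo-3,3-dimethyl-2-[(2Z)-3-methylhepta-2,6-dienyl]cyclohex-1-ene-1-carboxylate
Conditions: Pd(OAc)2 (5 mol %), dppp, CO (1 atm), Et3N, MeOH/DMF, 60 °C
Reagents that add atoms: carbon monoxide, [C-]#[O+]; methanol, CO
Why: Palladium-catalysed alkoxycarbonylation of the enol triflate (oxidative addition, CO insertion, methanolysis) installs the carbon that becomes the lactone CH2–O and makes the ring A alkene electron-poor, while the unactivated secondary alkyl bromide does not add to zerovalent palladium under these conditions.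

Step 10
Reactants: 16 methyl (4R)-4-bromo-3,3-dimethyl-2-[(2Z)-3-methylhepta-2,6-dienyl]cyclohex-1-ene-1-carboxylate
Product: 17 methyl (4R)-4-bromo-2-{[(2R,3S)-3-(but-3-enyl)-3-methyloxiran-2-yl]methyl}-3,3-dimethylcyclohex-1-ene-1-carboxylate
Conditions: D-fructose-derived Shi ketone (30 mol %), KHSO5 (as 2KHSO5·KHSO4·K2SO4), K2CO3, Bu4NHSO4, MeCN/CH2(OMe)2/aqueous buffer, 0 °C
Reagents that add atoms: potassium peroxymonosulfate KHSO5, [K+].[O-]S(=O)(=O)OO
Why: In the Shi epoxidation the chiral dioxirane should attack the electron-rich trisubstituted alkene much faster than the vinyl group or the tetrasubstituted enoate, and the spiro transition state should deliver oxygen to the face that gives the (2R,3S)-oxirane, the product of attack on the other face being a diastereomer that can be removed, at the latest after ring closure.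

Step 11
Reactants: 17 methyl (4R)-4-bromo-2-{[(2R,3S)-3-(but-3-enyl)-3-methyloxiran-2-yl]methyl}-3,3-dimethylcyclohex-1-ene-1-carboxylate
Product: 18 methyl (4R)-4-bromo-2-[(2R,3R)-3-chloro-2-hydroxy-3-methylhept-6-enyl]-3,3-dimethylcyclohex-1-ene-1-carboxylate
Conditions: HCl (Et2O solution), CH2Cl2, −40 °C
Reagents that add atoms: hydrogen chloride, Cl
Why: Acid-mediated halohydrin formation from a trisubstituted epoxide places chloride on the tertiary carbon C9 with inversion (Markovnikov, borderline SN2) and leaves the C10 oxygen in place, anti to the new C–Cl bond.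

Step 12
Reactants: 18 methyl (4R)-4-bromo-2-[(2R,3R)-3-chloro-2-hydroxy-3-methylhept-6-enyl]-3,3-dimethylcyclohex-1-ene-1-carboxylate
Product: 20 methyl (4R)-4-bromo-2-[(2S,3S)-3-bromo-2-chloro-3-methylhept-6-enyl]-3,3-dimethylcyclohex-1-ene-1-carboxylate, via C10 triflate 19 (not isolated)
Conditions: Tf2O, 2,6-di-tert-butyl-4-methylpyridine, CH2Cl2, −78 °C; then Bu4NBr, −78 → 0 °C
Reagents that add atoms: tetrabutylammonium bromide, CCCC[N+](CCCC)(CCCC)CCCC.[Br-]
Why: Proposed new method: the C10 triflate cannot be displaced directly because it is flanked by the fully substituted C9, so on warming it should ionise with anchimeric help from the anti tertiary chlorine, which moves to C10 with inversion through a chloronium ion whose charge sits mainly on C9, and bromide should then open that ion at C9 anti to chlorine to give the anti C9–Br/C10–Cl pair with both centres defined, the closest known reaction type being the halonium-mediated 1,2-halogen shift seen when vicinal halohydrins are activated at oxygen, together with the opening of unsymmetrical halonium ions by halide at the more substituted carbon.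

Step 13
Reactants: 20 methyl (4R)-4-bromo-2-[(2S,3S)-3-bromo-2-chloro-3-methylhept-6-enyl]-3,3-dimethylcyclohex-1-ene-1-carboxylate
Product: 21 (4S,5S)-4-bromo-6-[(5R)-5-bromo-2-(methoxycarbonyl)-6,6-dimethylcyclohex-1-en-1-yl]-5-chloro-4-methylhexanoic acid
Conditions: OsO4 (1 mol %), KHSO5 (as 2KHSO5·KHSO4·K2SO4), DMF, 23 °C
Reagents that add atoms: potassium peroxymonosulfate KHSO5, [K+].[O-]S(=O)(=O)OO; OsO4 (oxygen carrier), O=[Os](=O)(=O)=O
Why: OsO4-catalysed oxidative cleavage with peroxymonosulfate takes a monosubstituted alkene through the osmate ester and the aldehyde directly to the carboxylic acid, while the tetrasubstituted, electron-poor enoate does not react with OsO4.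

Step 14
Reactants: 21 (4S,5S)-4-bromo-6-[(5R)-5-bromo-2-(methoxycarbonyl)-6,6-dimethylcyclohex-1-en-1-yl]-5-chloro-4-methylhexanoic acid
Product: 22 (4S,5S)-4-bromo-6-[(5R)-5-bromo-2-(hydroxymethyl)-6,6-dimethylcyclohex-1-en-1-yl]-5-chloro-4-methylhexanoic acid
Conditions: i-Bu2AlH (excess), CH2Cl2, −78 °C
Reagents that add atoms: none
Why: i-Bu2AlH first turns the acid into an aluminium carboxylate that resists reduction at −78 °C and then reduces the conjugated methyl ester 1,2 to the allylic alcohol, giving the seco acid without touching the alkyl halides.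

Step 15
Reactants: 22 (4S,5S)-4-bromo-6-[(5R)-5-bromo-2-(hydroxymethyl)-6,6-dimethylcyclohex-1-en-1-yl]-5-chloro-4-methylhexanoic acid
Product: 23 (7S,8S,12R)-7,12-dibromo-8-chloro-7,11,11-trimethyl-3-oxabicyclo[8.4.0]tetradec-1(10)-en-4-one (ten-membered lactone fused to ring A)
Conditions: 2-methyl-6-nitrobenzoic anhydride, DMAP, CH2Cl2 (high dilution, slow addition of 22), 23 °C
Reagents that add atoms: none
Why: In the Shiina macrolactonisation the mixed anhydride acylates the primary allylic alcohol under DMAP catalysis at room temperature, and the cis ring A double bond holds both chain ends on the same side, which should ease closure of the ten-membered ring.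

Step 16
Reactants: 23 (7S,8S,12R)-7,12-dibromo-8-chloro-7,11,11-trimethyl-3-oxabicyclo[8.4.0]tetradec-1(10)-en-4-one
Product: 26 (4R,6R,9S,10S)-4,9-dibromo-10-chloro-5,5,9-trimethyl-1-methylidenespiro[5.5]undecane-7-carboxylic acid (C7 epimers), via silyl ketene acetal 24 (not isolated), via silyl ester 25 (not isolated)
Conditions: TBSOTf, Et3N, toluene, 0 → 80 °C; then 1 M HCl, THF, 0 °C
Reagents that add atoms: none
Why: Soft enolisation with TBSOTf and Et3N converts the lactone into its silyl ketene acetal, and on warming C7 bonds to C6 while the allylic CH2–O bond breaks in a concerted [3,3] shift (Ireland–Claisen rearrangement), the closest precedent being the ring contraction of medium-ring unsaturated lactones to carbocyclic acids. Ring B (C6–C11) closes by contraction of the ten-membered lactone, that is, by joining the two ends of a tether already in place and not by a direct cyclisation, and the ring A double bond moves to C1=CH2. The new quaternary centre C6 is controlled by the preset C9 and C10 centres: the six ring B atoms should assemble in a chair-like array with C5, C9–Br and C10–Cl equatorial, whereas attack on the other face of C6 would force C10–Cl syn-axial to C1 (the CIP descriptor of C6 reads R here and S in the target only because the C7 carboxyl changes ligand priorities). C7 forms as a mixture of epimers, which does not matter because its carboxyl is removed in step 17. The step needs the hindered tetrasubstituted alkene to react and the tertiary bromide to survive; the first is secured by the ring holding C7 against C6, the second by using an amine base and no metal amide.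

Step 17
Reactants: 26 (4R,6R,9S,10S)-4,9-dibromo-10-chloro-5,5,9-trimethyl-1-methylidenespiro[5.5]undecane-7-carboxylic acid
Product: 28 obtusane [(4R,6S,9S,10S)-4,9-dibromo-10-chloro-5,5,9-trimethyl-1-methylidenespiro[5.5]undecane], via thiohydroxamate ester 27 (not isolated)
Conditions: DCC, 1-hydroxypyridine-2(1H)-thione, DMAP (cat.), CH2Cl2, 0 °C, dark; then PhSeH, hν (visible), 0 °C
Reagents that add atoms: none
Why: In the Barton decarboxylation the thiohydroxamate ester fragments on irradiation to the C7 radical, which PhSeH should reduce at a near diffusion-controlled rate, faster than the 1,2-vinyl shift open to this homoallylic radical, and no stereocentre is formed or lost.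

**Compound list**
1 | 3-methylbut-2-en-1-ol (prenol) | CC(C)=CCO | starting material
2 | (2R)-2-bromo-3-chloro-3-methylbutan-1-ol | OC[C@@H](Br)C(C)(C)Cl | intermediate
3 | (2R)-2-bromo-3-chloro-3-methylbutyl trifluoromethanesulfonate | O=S(=O)(OC[C@@H](Br)C(C)(C)Cl)C(F)(F)F | intermediate
4 | methyl acetoacetate | COC(=O)CC(C)=O | starting material
5 | acetoacetate dianion (lithium sodium salt, formed in the flask) | [Li+].[Na+].[CH2-]C(=O)[CH-]C(=O)OC | intermediate
6 | methyl (6R)-6-bromo-7-chloro-7-methyl-3-oxooctanoate | COC(=O)CC(=O)CC[C@@H](Br)C(C)(C)Cl | intermediate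
7 | methyl (3R)-3-bromo-2,2-dimethyl-6-oxocyclohexane-1-carboxylate | COC(=O)C1C(=O)CC[C@@H](Br)C1(C)C | intermediate
8 | methyl (5R)-5-bromo-6,6-dimethyl-2-(trifluoromethylsulfonyloxy)cyclohex-1-ene-1-carboxylate | COC(=O)C1=C(OS(=O)(=O)C(F)(F)F)CC[C@@H](Br)C1(C)C | intermediate
9 | (4R)-4-bromo-2-(hydroxymethyl)-3,3-dimethylcyclohex-1-en-1-yl trifluoromethanesulfonate | OCC1=C(OS(=O)(=O)C(F)(F)F)CC[C@@H](Br)C1(C)C | intermediate
10 | (4R)-4-bromo-2-(bromomethyl)-3,3-dimethylcyclohex-1-en-1-yl trifluoromethanesulfonate | BrCC1=C(OS(=O)(=O)C(F)(F)F)CC[C@@H](Br)C1(C)C | intermediate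
11 | but-3-enylmagnesium bromide | C=CCC[Mg]Br | starting material
12 | propyne | CC#C | starting material
13 | but-3-enylcopper (formed in the flask) | C=CCC[Cu] | intermediate
14 | (1Z)-2-methylhexa-1,5-dienylcopper (formed in the flask) | [Cu]/C=C(/C)CCC=C | intermediate
15 | (4R)-4-bromo-3,3-dimethyl-2-[(2Z)-3-methylhepta-2,6-dienyl]cyclohex-1-en-1-yl trifluoromethanesulfonate | C=CCC/C(C)=C\CC1=C(OS(=O)(=O)C(F)(F)F)CC[C@@H](Br)C1(C)C | intermediate
16 | methyl (4R)-4-bromo-3,3-dimethyl-2-[(2Z)-3-methylhepta-2,6-dienyl]cyclohex-1-ene-1-carboxylate | C=CCC/C(C)=C\CC1=C(C(=O)OC)CC[C@@H](Br)C1(C)C | intermediate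
17 | methyl (4R)-4-bromo-2-{[(2R,3S)-3-(but-3-enyl)-3-methyloxiran-2-yl]methyl}-3,3-dimethylcyclohex-1-ene-1-carboxylate | C=CCC[C@]1(C)O[C@@H]1CC2=C(C(=O)OC)CC[C@@H](Br)C2(C)C | intermediate
18 | methyl (4R)-4-bromo-2-[(2R,3R)-3-chloro-2-hydroxy-3-methylhept-6-enyl]-3,3-dimethylcyclohex-1-ene-1-carboxylate | C=CCC[C@@](C)(Cl)[C@H](O)CC1=C(C(=O)OC)CC[C@@H](Br)C1(C)C | intermediate
19 | C10 trifluoromethanesulfonate of 18 (formed in the flask) | C=CCC[C@@](C)(Cl)[C@H](OS(=O)(=O)C(F)(F)F)CC1=C(C(=O)OC)CC[C@@H](Br)C1(C)C | intermediate
20 | methyl (4R)-4-bromo-2-[(2S,3S)-3-bromo-2-chloro-3-methylhept-6-enyl]-3,3-dimethylcyclohex-1-ene-1-carboxylate | C=CCC[C@](C)(Br)[C@@H](Cl)CC1=C(C(=O)OC)CC[C@@H](Br)C1(C)C | intermediate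
21 | (4S,5S)-4-bromo-6-[(5R)-5-bromo-2-(methoxycarbonyl)-6,6-dimethylcyclohex-1-en-1-yl]-5-chloro-4-methylhexanoic acid | OC(=O)CC[C@](C)(Br)[C@@H](Cl)CC1=C(C(=O)OC)CC[C@@H](Br)C1(C)C | intermediate
22 | (4S,5S)-4-bromo-6-[(5R)-5-bromo-2-(hydroxymethyl)-6,6-dimethylcyclohex-1-en-1-yl]-5-chloro-4-methylhexanoic acid | OC(=O)CC[C@](C)(Br)[C@@H](Cl)CC1=C(CO)CC[C@@H](Br)C1(C)C | intermediate
23 | (7S,8S,12R)-7,12-dibromo-8-chloro-7,11,11-trimethyl-3-oxabicyclo[8.4.0]tetradec-1(10)-en-4-one | O=C1CC[C@](C)(Br)[C@@H](Cl)CC2=C(CO1)CC[C@@H](Br)C2(C)C | intermediate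
24 | tert-butyldimethylsilyl ketene acetal of 23 (formed in the flask) | CC(C)(C)[Si](C)(C)OC1=CC[C@](C)(Br)[C@@H](Cl)CC2=C(CO1)CC[C@@H](Br)C2(C)C | intermediate
25 | tert-butyldimethylsilyl ester of 26 (formed in the flask) | C=C1CC[C@@H](Br)C(C)(C)[C@]12C(C(=O)O[Si](C)(C)C(C)(C)C)C[C@](C)(Br)[C@@H](Cl)C2 | intermediate
26 | (4R,6R,9S,10S)-4,9-dibromo-10-chloro-5,5,9-trimethyl-1-methylidenespiro[5.5]undecane-7-carboxylic acid (C7 epimers) | C=C1CC[C@@H](Br)C(C)(C)[C@]12C(C(=O)O)C[C@](C)(Br)[C@@H](Cl)C2 | intermediate
27 | 2-thioxopyridin-1(2H)-yl ester of 26 (formed in the flask) | C=C1CC[C@@H](Br)C(C)(C)[C@]12C(C(=O)ON3C=CC=CC3=S)C[C@](C)(Br)[C@@H](Cl)C2 | intermediate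
28 | obtusane, (4R,6S,9S,10S)-4,9-dibromo-10-chloro-5,5,9-trimethyl-1-methylidenespiro[5.5]undecane | C=C1CC[C@@H](Br)C(C)(C)[C@]12CC[C@](C)(Br)[C@@H](Cl)C2 | target

**Step count and risks**

Total steps: 17. Longest linear sequence: 17 steps (1 → 28); compounds 4, 11 and 12 enter as purchased materials.

The three steps most likely to fail are step 12, step 15 and step 4.

In step 12 the ionisation may not be steered by chlorine alone. Loss of a proton from the chloronium ion (elimination), capture of C10 by the ring A ester carbonyl, or bromide attack after the bridged ion has opened (loss of configuration at C9) would all lower the return. The fallback uses only known reaction types and sets out from epoxide 17. Li2CuCl4 in THF should open the oxirane at the less substituted carbon C10 with inversion to give methyl (4R)-4-bromo-2-[(2S,3S)-2-chloro-3-hydroxy-3-methylhept-6-enyl]-3,3-dimethylcyclohex-1-ene-1-carboxylate F1. Me3SiBr in CH2Cl2 at −40 °C should then exchange the tertiary hydroxyl for bromide by ionisation, the anti chlorine on C10 shielding one face of C9 so that bromide enters where oxygen left. The sequence comes back to the route at 20.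

In step 15 intermolecular acylation (dimer and oligomer formation) may outrun closure of the ten-membered ring, and the carboxylate may displace the tertiary bromide to a γ-lactone before it is activated. The fallback sets out from 22 and comes back at 23 but closes the ring through the other bond of the ester. Under Mitsunobu conditions (PPh3, DIAD, toluene, high dilution, 0 °C) the allylic alcohol is activated and the carboxylate attacks the CH2 carbon, so the acid is never turned into an acylating agent and no amine base is present. No compound outside the list arises (F0).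

In step 4 the enol oxygen may win over the enol carbon in trapping the bromonium ion, or bromonium transfer between molecules may erode the enantiomeric purity set in step 1. The fallback sets out from 6. The O-cyclisation is allowed to run to completion in (CF3)2CHOH, and the product, methyl 2-[(5R)-5-bromo-6,6-dimethyloxan-2-ylidene]acetate F2, is then treated with SnCl4 in CH2Cl2 (−78 → 0 °C). The Lewis acid should re-ionise the tertiary C–O bond to the same bromonium ion and let the irreversible C–C closure accumulate, a kinetic-to-thermodynamic isomerisation of the type expected for cation–olefin cyclisations of β-keto esters. It comes back to the route at 7.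

**Further compounds**
F1 | step 12 | methyl (4R)-4-bromo-2-[(2S,3S)-2-chloro-3-hydroxy-3-methylhept-6-enyl]-3,3-dimethylcyclohex-1-ene-1-carboxylate | C=CCC[C@](C)(O)[C@@H](Cl)CC1=C(C(=O)OC)CC[C@@H](Br)C1(C)C
F0 | step 15 | none | none
F2 | step 4 | methyl 2-[(5R)-5-bromo-6,6-dimethyloxan-2-ylidene]acetate | COC(=O)C=C1CC[C@@H](Br)C(C)(C)O1
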